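**Retrosynthetic overview**
- Last bond: the quinone C–C(triene) bond, made by Stille coupling of an iodoquinone that already carries the upper amide (fragments A+B) with an all-E stannyl trienamide that already carries the aminocyclopentenone (fragment C).
- The iodoquinone comes from oxidative demethylation of a 2,5-dimethoxyanilide, itself from amide formation between (2E,4E,6R)-2,4,6-trimethyldeca-2,4-dienoic acid (A) and 3-chloro-4-iodo-2,5-dimethoxyaniline (B).
- A: two Wittig olefinations on (R)-2-methylhexanal; the stereocentre is set by Evans methylation of an N-hexanoyl oxazolidinone.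
- B: hydroquinone by mono-methylation, ortho-chlorination, ortho-nitration, methylation, reduction and para-iodination. C: stannylacrolein (from propargyl alcohol) plus a phosphonocrotonate (Horner–Wadsworth–Emmons), then amide formation with 2-aminocyclopentane-1,3-dione.
- Rings: none is built. The six-membered ring comes from hydroquinone and is oxidised to the quinone one step before the end; the five-membered ring comes from cyclopentane-1,3-dione.

Assumption: the cyclopentenone amide is the enol tautomer drawn in the SMILES; the oxazolidinone auxiliary, the two phosphoranes, P(OEt)3 and Bu3SnH are bought and used as reagents.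

**Fragment A: the dienoic acid**

Step 1
Reactants: 1 hexanoyl chloride
Product: 2 (R)-4-benzyl-3-hexanoyl-1,3-oxazolidin-2-one
Conditions: (R)-4-benzyl-1,3-oxazolidin-2-one, Et3N, DMAP (cat.), CH2Cl2, 0 °C to rt
Reagents that add atoms: (R)-4-benzyl-1,3-oxazolidin-2-one, O=C1N[C@H](Cc2ccccc2)CO1
Why: DMAP-catalysed N-acylation of the oxazolidinone by the acid chloride installs the chiral auxiliary.

Step 2
Reactants: 2 (R)-4-benzyl-3-hexanoyl-1,3-oxazolidin-2-one
Product: 4 (R)-4-benzyl-3-[(2R)-2-methylhexanoyl]-1,3-oxazolidin-2-one, via sodium Z-enolate 3 (not isolated)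
Conditions: NaN(SiMe3)2, THF, −78 °C; then MeI, −78 °C
Reagents that add atoms: iodomethane, CI
Why: Evans asymmetric alkylation, in which the chelated Z-enolate is methylated on the face opposite the benzyl group of the (R)-auxiliary to set the (2R) centre (the later C6 of the side chain), the minor diastereomer being removed by chromatography.

Step 3
Reactants: 4 (R)-4-benzyl-3-[(2R)-2-methylhexanoyl]-1,3-oxazolidin-2-one
Product: 5 (2R)-2-methylhexan-1-ol
Conditions: LiBH4, MeOH (1 equiv), Et2O, 0 °C
Reagents that add atoms: none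
Why: Reductive cleavage of the imide by hydride attack at the exocyclic carbonyl releases the primary alcohol and the auxiliary without touching the stereocentre.

Step 4
Reactants: 5 (2R)-2-methylhexan-1-ol
Product: 6 (2R)-2-methylhexanal
Conditions: TEMPO (10 mol %), PhI(OAc)2, CH2Cl2, rt; crude solution used at once
Reagents that add atoms: none
Why: Oxoammonium (TEMPO) oxidation stops at the aldehyde under near-neutral conditions, so the α-stereocentre is not epimerised.

Step 5
Reactants: 6 (2R)-2-methylhexanal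
Product: 7 (2E,4R)-2,4-dimethyloct-2-enal
Conditions: Ph3P=C(Me)CHO, toluene, 100 °C
Reagents that add atoms: 2-(triphenylphosphoranylidene)propanal, CC(C=O)=P(c1ccccc1)(c1ccccc1)c1ccccc1
Why: Wittig olefination with a stabilised formyl ylide gives the E-trisubstituted enal, and the weakly basic ylide leaves the adjacent stereocentre intact.

Step 6
Reactants: 7 (2E,4R)-2,4-dimethyloct-2-enal
Product: 8 ethyl (2E,4E,6R)-2,4,6-trimethyldeca-2,4-dienoate
Conditions: Ph3P=C(Me)CO2Et, toluene, 100 °C
Reagents that add atoms: ethyl 2-(triphenylphosphoranylidene)propanoate, CCOC(=O)C(C)=P(c1ccccc1)(c1ccccc1)c1ccccc1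
Why: A second Wittig olefination with a stabilised α-branched ylide forms the 2E alkene selectively and leaves the 4E alkene and C6 untouched.

Step 7
Reactants: 8 ethyl (2E,4E,6R)-2,4,6-trimethyldeca-2,4-dienoate
Product: 9 (2E,4E,6R)-2,4,6-trimethyldeca-2,4-dienoic acid
Conditions: LiOH, THF/MeOH/H2O, 50 °C; then 1 M HCl
Reagents that add atoms: lithium hydroxide, [Li+].[OH-] (supplies the carboxyl OH oxygen)
Why: Saponification of the ester; the remote allylic stereocentre is not acidic enough to epimerise.

**Fragment B: the iodoaniline**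

Step 8
Reactants: 10 hydroquinone
Product: 11 4-methoxyphenol
Conditions: Me2SO4 (1.0 equiv), NaOH, H2O, 20 °C, N2
Reagents that add atoms: dimethyl sulfate, COS(=O)(=O)OC
Why: Williamson etherification with limiting alkylating agent gives the mono-ether, which is separated by extraction from hydroquinone (stays in water) and the neutral diether (insoluble in aqueous NaOH).

Step 9
Reactants: 11 4-methoxyphenol
Product: 12 2-chloro-4-methoxyphenol
Conditions: SO2Cl2, CH2Cl2, 0 °C to rt
Reagents that add atoms: sulfuryl chloride, ClS(Cl)(=O)=O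
Why: Electrophilic aromatic chlorination goes ortho to the free OH, the stronger director, because the para position is blocked.

Step 10
Reactants: 12 2-chloro-4-methoxyphenol
Product: 13 2-chloro-4-methoxy-6-nitrophenol
Conditions: HNO3 (65 %, 1.05 equiv), AcOH, 0–10 °C
Reagents that add atoms: nitric acid, O[N+](=O)[O-]
Why: Electrophilic nitration takes the only remaining position ortho to the phenol OH, which places nitrogen and chlorine on either side of the same oxygen.

Step 11
Reactants: 13 2-chloro-4-methoxy-6-nitrophenol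
Product: 14 1-chloro-2,5-dimethoxy-3-nitrobenzene
Conditions: MeI, K2CO3, DMF, 50 °C
Reagents that add atoms: iodomethane, CI
Why: Williamson O-methylation of the acidic nitrophenoxide proceeds despite the two ortho substituents.

Step 12
Reactants: 14 1-chloro-2,5-dimethoxy-3-nitrobenzene
Product: 15 3-chloro-2,5-dimethoxyaniline
Conditions: H2 (1 atm), 5 % Pt/C (sulfided), EtOAc, rt
Reagents that add atoms: none
Why: Catalytic hydrogenation over sulfided platinum reduces the nitro group without hydrodechlorination.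

Step 13
Reactants: 15 3-chloro-2,5-dimethoxyaniline
Product: 16 3-chloro-4-iodo-2,5-dimethoxyaniline
Conditions: N-iodosuccinimide (1.0 equiv), MeCN, 0 °C, dark
Reagents that add atoms: N-iodosuccinimide, O=C1CCC(=O)N1I
Why: Electrophilic aromatic iodination is directed para to the free NH2 (also ortho to the C5 methoxy group), which puts iodine between Cl and OMe.

**Fragment C: the stannyl trienamide**

Step 14
Reactants: 17 cyclopentane-1,3-dione
Product: 18 2-nitrocyclopentane-1,3-dione (enol form, 3-hydroxy-2-nitrocyclopent-2-en-1-one)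
Conditions: fuming HNO3, Et2O, 0 °C
Reagents that add atoms: nitric acid, O[N+](=O)[O-]
Why: Electrophilic nitration of the enolised 1,3-dione occurs at the nucleophilic C2.

Step 15
Reactants: 18 2-nitrocyclopentane-1,3-dione
Product: 19 2-amino-3-hydroxycyclopent-2-en-1-one hydrochloride
Conditions: H2 (3 atm), 10 % Pd/C, HCl (1.1 equiv), MeOH, rt
Reagents that add atoms: hydrogen chloride, Cl
Why: Catalytic hydrogenation reduces the nitro group, and HCl traps the amine as its stable salt so that it cannot self-condense.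

Step 16
Reactants: 20 prop-2-yn-1-ol
Product: 21 (E)-3-(tributylstannyl)prop-2-en-1-ol
Conditions: Bu3SnH, AIBN (cat.), neat, 80 °C; chromatography
Reagents that add atoms: tributyltin hydride, CCCC[SnH](CCCC)CCCC
Why: Radical hydrostannation of the terminal alkyne equilibrates through reversible stannyl-radical addition to the E-β-vinylstannane, and the minor Z and α isomers are removed on silica.

Step 17
Reactants: 21 (E)-3-(tributylstannyl)prop-2-en-1-ol
Product: 22 (E)-3-(tributylstannyl)prop-2-enal
Conditions: MnO2 (excess), CH2Cl2, rt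
Reagents that add atoms: none
Why: Neutral allylic oxidation with MnO2 gives the enal without protodestannylation or E/Z isomerisation.

Step 18
Reactants: 23 methyl (E)-4-bromobut-2-enoate
Product: 24 methyl (E)-4-(diethoxyphosphoryl)but-2-enoate
Conditions: P(OEt)3, neat, 120 °C
Reagents that add atoms: triethyl phosphite, CCOP(OCC)OCC
Why: Michaelis–Arbuzov reaction of the allylic bromide, with loss of the ethyl group from the phosphonium intermediate, gives the vinylogous phosphonate.

Step 19
Reactants: 24 methyl (E)-4-(diethoxyphosphoryl)but-2-enoate; 22 (E)-3-(tributylstannyl)prop-2-enal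
Product: 26 methyl (2E,4E,6E)-7-(tributylstannyl)hepta-2,4,6-trienoate, via lithiated phosphonate 25 (not isolated)
Conditions: LiN(SiMe3)2, THF, −78 °C; then 22, −78 to 0 °C
Reagents that add atoms: none
Why: Vinylogous Horner–Wadsworth–Emmons olefination forms the new 4E alkene with high E selectivity while the existing E alkenes and the C–Sn bond are retained.

Step 20
Reactants: 26 methyl (2E,4E,6E)-7-(tributylstannyl)hepta-2,4,6-trienoate
Product: 27 (2E,4E,6E)-7-(tributylstannyl)hepta-2,4,6-trienoic acid
Conditions: LiOH, THF/MeOH/H2O, rt; then AcOH to pH 5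
Reagents that add atoms: lithium hydroxide, [Li+].[OH-] (supplies the carboxyl OH oxygen)
Why: Saponification followed by weak-acid work-up frees the acid without protodestannylation of the electron-poor trienylstannane.

Step 21
Reactants: 27 (2E,4E,6E)-7-(tributylstannyl)hepta-2,4,6-trienoic acid; 19 2-amino-3-hydroxycyclopent-2-en-1-one hydrochloride
Product: 28 (2E,4E,6E)-N-(2-hydroxy-5-oxocyclopent-1-en-1-yl)-7-(tributylstannyl)hepta-2,4,6-trienamide
Conditions: EDC·HCl, HOBt, Et3N, DMF, 0 °C to rt
Reagents that add atoms: none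
Why: Carbodiimide/HOBt amide coupling under near-neutral conditions spares the C–Sn bond, and any O-acyl enol ester rearranges to the more stable N-acyl amide.

**Assembly**

Step 22
Reactants: 9 (2E,4E,6R)-2,4,6-trimethyldeca-2,4-dienoic acid; 16 3-chloro-4-iodo-2,5-dimethoxyaniline
Product: 30 (2E,4E,6R)-N-(3-chloro-4-iodo-2,5-dimethoxyphenyl)-2,4,6-trimethyldeca-2,4-dienamide, via dienoyl chloride 29 (not isolated)
Conditions: (COCl)2, DMF (cat.), CH2Cl2, 0 °C to rt, evaporate; then 16, pyridine, CH2Cl2, 0 °C to rt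
Reagents that add atoms: oxalyl chloride, O=C(Cl)C(Cl)=O (its chlorine is in 29 only; none of its atoms remain in 30)
Why: N-acylation through the acid chloride drives amide formation with the weakly nucleophilic, halogen-deactivated aniline without isomerising the diene.

Step 23
Reactants: 30 (2E,4E,6R)-N-(3-chloro-4-iodo-2,5-dimethoxyphenyl)-2,4,6-trimethyldeca-2,4-dienamide
Product: 31 (2E,4E,6R)-N-(5-chloro-4-iodo-3,6-dioxocyclohexa-1,4-dien-1-yl)-2,4,6-trimethyldeca-2,4-dienamide
Conditions: (NH4)2Ce(NO3)6 (2.5 equiv), MeCN/H2O, 0 °C, 10 min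
Reagents that add atoms: water, O (supplies both quinone carbonyl oxygens)
Why: Oxidative demethylation by tetravalent cerium converts the electron-rich 1,4-dimethoxyarene into the p-quinone, while the carbonyl-conjugated dienamide and both carbon–halogen bonds survive the short, cold reaction.

Step 24
Reactants: 31 (2E,4E,6R)-N-(5-chloro-4-iodo-3,6-dioxocyclohexa-1,4-dien-1-yl)-2,4,6-trimethyldeca-2,4-dienamide; 28 (2E,4E,6E)-N-(2-hydroxy-5-oxocyclopent-1-en-1-yl)-7-(tributylstannyl)hepta-2,4,6-trienamide
Product: 32 chinikomycin B, (2E,4E,6R)-N-[5-chloro-4-[(1E,3E,5E)-7-[(2-hydroxy-5-oxocyclopent-1-en-1-yl)amino]-7-oxohepta-1,3,5-trien-1-yl]-3,6-dioxocyclohexa-1,4-dien-1-yl]-2,4,6-trimethyldeca-2,4-dienamide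
Conditions: Pd2(dba)3 (5 mol %), AsPh3 (40 mol %), DMF, rt, dark, Ar
Reagents that add atoms: none
Why: Stille cross-coupling, in which zerovalent palladium inserts into the activated quinone C–I bond far faster than into C–Cl, and transmetalation and reductive elimination retain alkene geometry to give the all-E triene under neutral conditions.

**Compound list**
1 | hexanoyl chloride | CCCCCC(Cl)=O | starting material
2 | (R)-4-benzyl-3-hexanoyl-1,3-oxazolidin-2-one | CCCCCC(=O)N1[C@H](Cc2ccccc2)COC1=O | intermediate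
3 | sodium (Z)-enolate of 2 | CCCC/C=C(\[O-])N1[C@H](Cc2ccccc2)COC1=O.[Na+] | intermediate
4 | (R)-4-benzyl-3-[(2R)-2-methylhexanoyl]-1,3-oxazolidin-2-one | CCCC[C@@H](C)C(=O)N1[C@H](Cc2ccccc2)COC1=O | intermediate
5 | (2R)-2-methylhexan-1-ol | CCCC[C@@H](C)CO | intermediate
6 | (2R)-2-methylhexanal | CCCC[C@@H](C)C=O | intermediate
7 | (2E,4R)-2,4-dimethyloct-2-enal | CCCC[C@@H](C)/C=C(\C)C=O | intermediate
8 | ethyl (2E,4E,6R)-2,4,6-trimethyldeca-2,4-dienoate | CCCC[C@@H](C)/C=C(C)/C=C(\C)C(=O)OCC | intermediate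
9 | (2E,4E,6R)-2,4,6-trimethyldeca-2,4-dienoic acid | CCCC[C@@H](C)/C=C(C)/C=C(\C)C(=O)O | intermediate
10 | hydroquinone | Oc1ccc(O)cc1 | starting material
11 | 4-methoxyphenol | COc1ccc(O)cc1 | intermediate
12 | 2-chloro-4-methoxyphenol | COc1ccc(O)c(Cl)c1 | intermediate
13 | 2-chloro-4-methoxy-6-nitrophenol | COc1cc(Cl)c(O)c([N+](=O)[O-])c1 | intermediate
14 | 1-chloro-2,5-dimethoxy-3-nitrobenzene | COc1cc(Cl)c(OC)c([N+](=O)[O-])c1 | intermediate
15 | 3-chloro-2,5-dimethoxyaniline | COc1cc(N)c(OC)c(Cl)c1 | intermediate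
16 | 3-chloro-4-iodo-2,5-dimethoxyaniline | COc1cc(N)c(OC)c(Cl)c1I | intermediate
17 | cyclopentane-1,3-dione | O=C1CCC(=O)C1 | starting material
18 | 2-nitrocyclopentane-1,3-dione (enol form) | O=C1CCC(O)=C1[N+](=O)[O-] | intermediate
19 | 2-amino-3-hydroxycyclopent-2-en-1-one hydrochloride | NC1=C(O)CCC1=O.Cl | intermediate
20 | prop-2-yn-1-ol | C#CCO | starting material
21 | (E)-3-(tributylstannyl)prop-2-en-1-ol | CCCC[Sn](CCCC)(CCCC)/C=C/CO | intermediate
22 | (E)-3-(tributylstannyl)prop-2-enal | CCCC[Sn](CCCC)(CCCC)/C=C/C=O | intermediate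
23 | methyl (E)-4-bromobut-2-enoate | COC(=O)/C=C/CBr | starting material
24 | methyl (E)-4-(diethoxyphosphoryl)but-2-enoate | CCOP(=O)(C/C=C/C(=O)OC)OCC | intermediate
25 | lithium salt of 24 (anion at C4) | [Li+].CCOP(=O)([CH-]/C=C/C(=O)OC)OCC | intermediate
26 | methyl (2E,4E,6E)-7-(tributylstannyl)hepta-2,4,6-trienoate | COC(=O)/C=C/C=C/C=C/[Sn](CCCC)(CCCC)CCCC | intermediate
27 | (2E,4E,6E)-7-(tributylstannyl)hepta-2,4,6-trienoic acid | OC(=O)/C=C/C=C/C=C/[Sn](CCCC)(CCCC)CCCC | intermediate
28 | (2E,4E,6E)-N-(2-hydroxy-5-oxocyclopent-1-en-1-yl)-7-(tributylstannyl)hepta-2,4,6-trienamide | O=C(/C=C/C=C/C=C/[Sn](CCCC)(CCCC)CCCC)NC1=C(O)CCC1=O | intermediate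
29 | (2E,4E,6R)-2,4,6-trimethyldeca-2,4-dienoyl chloride | CCCC[C@@H](C)/C=C(C)/C=C(\C)C(Cl)=O | intermediate
30 | (2E,4E,6R)-N-(3-chloro-4-iodo-2,5-dimethoxyphenyl)-2,4,6-trimethyldeca-2,4-dienamide | CCCC[C@@H](C)/C=C(C)/C=C(\C)C(=O)Nc1cc(OC)c(I)c(Cl)c1OC | intermediate
31 | (2E,4E,6R)-N-(5-chloro-4-iodo-3,6-dioxocyclohexa-1,4-dien-1-yl)-2,4,6-trimethyldeca-2,4-dienamide | CCCC[C@@H](C)/C=C(C)/C=C(\C)C(=O)NC1=CC(=O)C(I)=C(Cl)C1=O | intermediate
32 | chinikomycin B | CCCC[C@@H](C)/C=C(C)/C=C(\C)C(=O)NC1=CC(=O)C(/C=C/C=C/C=C/C(=O)NC2=C(O)CCC2=O)=C(Cl)C1=O | target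

**Totals**
Total step count: 24. Longest linear sequence: 10 steps (1 → 2 → 4 → 5 → 6 → 7 → 8 → 9 → 30 → 31 → 32).

**Steps most likely to fail, with fallbacks**

Step 13, regiochemistry of the iodination. Iodine may also enter ortho to NH2 at C6. The fallback sets out from 15 and comes back at 16, replacing electrophilic substitution by directed metalation. Paal–Knorr condensation of 15 with hexane-2,5-dione (TsOH cat., toluene, reflux) gives 1-(3-chloro-2,5-dimethoxyphenyl)-2,5-dimethyl-1H-pyrrole F1, in which nitrogen no longer activates or directs. Lithium 2,2,6,6-tetramethylpiperidide in THF at −78 °C removes the most acidic ring proton, the one flanked by Cl and OMe, to give [2-chloro-4-(2,5-dimethylpyrrol-1-yl)-3,6-dimethoxyphenyl]lithium F2. Quenching with I2 gives 1-(3-chloro-4-iodo-2,5-dimethoxyphenyl)-2,5-dimethyl-1H-pyrrole F3, and NH2OH·HCl/Et3N in EtOH/H2O at reflux releases 16.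

Step 21, amide formation in the presence of the C–Sn bond. Protodestannylation by the acidic enol or sluggish acylation of the weakly nucleophilic amine could spoil it. The fallback sets out from 24 and comes back at 28, making the amide before any tin is present. Selective saponification of the carboxylic ester of 24 (LiOH 1.0 equiv, THF/H2O, 0 °C) gives (E)-4-(diethoxyphosphoryl)but-2-enoic acid F4. Coupling with 19 (EDC·HCl, HOBt, Et3N, DMF) gives (E)-4-(diethoxyphosphoryl)-N-(2-hydroxy-5-oxocyclopent-1-en-1-yl)but-2-enamide F5. A Horner–Wadsworth–Emmons reaction of F5 with 22 (LiOH·H2O in excess, 4 Å molecular sieves, THF, rt) then gives 28.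

Step 24, Stille coupling on the iodoquinone. The quinone may oxidise the catalyst or the stannane, or be attacked by the enol. The fallback sets out from 30 and comes back at 32, coupling at the arene stage and oxidising last. Stille coupling of 30 with 28 (Pd2(dba)3, AsPh3, CuI, NMP, 60 °C) gives (2E,4E,6R)-N-[3-chloro-4-[(1E,3E,5E)-7-[(2-hydroxy-5-oxocyclopent-1-en-1-yl)amino]-7-oxohepta-1,3,5-trien-1-yl]-2,5-dimethoxyphenyl]-2,4,6-trimethyldeca-2,4-dienamide F6. Oxidative demethylation of F6 with (NH4)2Ce(NO3)6 in MeCN/H2O at 0 °C then gives 32.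

**Further compounds**
F1 | step 13 | 1-(3-chloro-2,5-dimethoxyphenyl)-2,5-dimethyl-1H-pyrrole | COc1cc(-n2c(C)ccc2C)c(OC)c(Cl)c1
F2 | step 13 | [2-chloro-4-(2,5-dimethylpyrrol-1-yl)-3,6-dimethoxyphenyl]lithium | [Li]c1c(Cl)c(OC)c(-n2c(C)ccc2C)cc1OC
F3 | step 13 | 1-(3-chloro-4-iodo-2,5-dimethoxyphenyl)-2,5-dimethyl-1H-pyrrole | COc1cc(-n2c(C)ccc2C)c(OC)c(Cl)c1I
F4 | step 21 | (E)-4-(diethoxyphosphoryl)but-2-enoic acid | CCOP(=O)(C/C=C/C(=O)O)OCC
F5 | step 21 | (E)-4-(diethoxyphosphoryl)-N-(2-hydroxy-5-oxocyclopent-1-en-1-yl)but-2-enamide | CCOP(=O)(C/C=C/C(=O)NC1=C(O)CCC1=O)OCC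
F6 | step 24 | (2E,4E,6R)-N-[3-chloro-4-[(1E,3E,5E)-7-[(2-hydroxy-5-oxocyclopent-1-en-1-yl)amino]-7-oxohepta-1,3,5-trien-1-yl]-2,5-dimethoxyphenyl]-2,4,6-trimethyldeca-2,4-dienamide | CCCC[C@@H](C)/C=C(C)/C=C(\C)C(=O)Nc1cc(OC)c(/C=C/C=C/C=C/C(=O)NC2=C(O)CCC2=O)c(Cl)c1OC
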